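**Plan**

1. Retrosynthesis: the two sulfate esters (O–S) are removed first. The C40 chain is then cut at C10–C11 and C10'–C11' into two identical C14 dienyl iodides and a central C12 pentaenyl bis-stannane made from the C10 dialdehyde.
2. Each dienyl iodide is cut back through C9–CH3 (carboalumination), C8–C9 (Sonogashira) and the C7–C8 triple bond to a ring methyl ketone whose acetyl group is C7/C8.
3. The ring is cut at C1–C2 and C5–C6. In each cyclohexane end ring, C1 (gem-dimethyl) and C6 (side chain) are the β- and α-carbons of mesityl oxide and C2–C5 (methyl on C5) are piperylene, so the [4+2] adduct has its only double bond at C3=C4, where the cis-diol is needed.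
4. Forward: ring by Diels–Alder (step 1), C3/C4 diol, differentiation of the two hydroxyls, chain growth C7 to C10, twofold coupling to the centre, 4-O-sulfation, final desilylation.
5. Stereochemistry: C5 from the chiral Lewis acid, C6 by epimerisation to trans, C3/C4 by substrate-controlled Woodward cis-hydroxylation on the face syn to the axial C1 methyl. All E double bonds come from syn hydro-/carbometalation, Takai-type olefination and stereoretentive couplings.

Key step: step 1

Remark (numbering): carotenoid locants are used for the ring in all names: C1 gem-dimethyl, C2 CH2, C3, C4, C5 (methyl), C6 (side chain), chain C7 onward.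

Remark (assumption): the sense of induction for an acyclic β,β-disubstituted enone is not established. The diphenylprolinol-derived catalyst is equally available in both mirror-image forms, and the one that delivers (5S) is fixed by the first correlation.

Remark (assumption): the target is drawn as the free bis(hydrogen sulfate). The last step releases this acid form on a cold acidic resin, and for storage it would be neutralised at once to the disodium salt.

**Route**

Step 1
Reactants: 1 (E)-penta-1,3-diene; 2 4-methylpent-3-en-2-one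
Product: 4 1-[(1R,2S)-2,6,6-trimethylcyclohex-3-en-1-yl]ethan-1-one (trans ketone), via cis endo adduct 3 (not isolated)
Conditions: 3,3-diphenyl-1-(o-tolyl)tetrahydro-1H,3H-pyrrolo[1,2-c][1,3,2]oxazaborole (0.2 equiv, the enantiomer that delivers the 5S adduct 3), AlBr3 (0.16 equiv), 1 (3 equiv), CH2Cl2, −40 → 0 °C; then NaOMe (0.1 equiv), MeOH, rt
Reagents that add atoms: none
Why: Proposed new method: the AlBr3-activated oxazaborolidine is a cationic boron Lewis acid that binds the carbonyl oxygen of 2 and lowers the enone LUMO enough for a concerted, asynchronous suprafacial [4+2] addition of 1, the closest known reactions being the racemic AlCl3-catalysed cycloaddition of these same two partners and enantioselective cycloadditions of acrylates and less substituted enones under this catalyst type. The six-membered ring closes in that single intermolecular cycloaddition, the C1–C2 and C5–C6 bonds forming together across the diene termini. Regiochemistry follows from the larger HOMO coefficient at the unsubstituted diene terminus, which meets the β-carbon of the enone and so places the C5 methyl next to the acetyl-bearing C6. C5 is controlled by the catalyst: two-point binding of the enone (B–O and α-C–H···O contacts) screens one enone face, and endo approach of the (E)-diene to the open face gives the cis adduct 3 with C5 as required. C6 is controlled thermodynamically, since NaOMe epimerises the centre α to the ketone to the trans diequatorial isomer 4. The step needs face selectivity together with endo selectivity (an exo adduct from the same face would be the enantiomer of 4), and it relies on the endo preference of the acetyl group and on the (E) geometry of 1, the (Z) isomer being unable to reach the reactive s-cis conformation.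

Step 2
Reactants: 4 trans ketone
Product: 7 (3R,4S,5R,6R)-6-acetyl-1,1,5-trimethylcyclohexane-3,4-diol, via iodo acetate 5 (not isolated), via hydroxy acetate 6 (not isolated)
Conditions: I2 (1.05 equiv), AgOAc (2.2 equiv), AcOH, rt; then H2O (1 equiv), 90 °C; then K2CO3 (0.2 equiv), MeOH, rt
Reagents that add atoms: silver acetate, CC(=O)[O-].[Ag+]
Why: Woodward cis-hydroxylation, in which the iodonium ion forms on the open face anti to the axial C1 methyl, acetate opens it trans-diaxially at C3 from the hindered face, and displacement of the C4 iodide by the neighbouring acetate (acetoxonium ion, then water) puts both oxygens on the face syn to the acetyl group, the same course that delivers the hindered-face diol from conformationally locked cyclohexenes with an axial homoallylic methyl, while the final methanolysis frees the diol and leaves C6 trans.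

Step 3
Reactants: 7 diol
Product: 8 (3R,4S,5R,6R)-6-acetyl-1,1,5-trimethyl-4-(triethylsilyloxy)cyclohexan-3-ol
Conditions: TESCl (1.05 equiv), imidazole, CH2Cl2, −30 → 0 °C
Reagents that add atoms: chlorotriethylsilane, CC[Si](Cl)(CC)CC
Why: Regioselective silylation, since the C4 hydroxyl is equatorial whereas the C3 hydroxyl is axial and syn-axial to the C1 methyl and therefore much slower to react with a silyl chloride.

Step 4
Reactants: 8 mono-silyl ether
Product: 9 (3R,4S,5R,6R)-6-acetyl-3-(tert-butyldimethylsilyloxy)-1,1,5-trimethyl-4-(triethylsilyloxy)cyclohexane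
Conditions: TBSOTf (1.3 equiv), 2,6-lutidine, CH2Cl2, −78 → 0 °C
Reagents that add atoms: tert-butyldimethylsilyl trifluoromethanesulfonate, CC(C)(C)[Si](C)(C)OS(=O)(=O)C(F)(F)F
Why: Silylation with a silyl triflate, which is reactive enough for the hindered axial C3 hydroxyl while the weak base at low temperature leaves the hindered ketone unenolised.

Step 5
Reactants: 9 bis-silyl ketone
Product: 11 (3R,4S,5R,6R)-3-(tert-butyldimethylsilyloxy)-6-ethynyl-1,1,5-trimethyl-4-(triethylsilyloxy)cyclohexane, via enol phosphate 10 (not isolated)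
Conditions: LiN(iPr)2 (1.1 equiv), THF, −78 °C; ClP(O)(OEt)2, −78 °C → rt; then LiN(iPr)2 (2.5 equiv), −78 °C → rt; aq NH4Cl
Reagents that add atoms: none
Why: Methyl ketone to terminal alkyne by kinetic deprotonation at the methyl group, O-phosphorylation and base-induced β-elimination of diethyl phosphate (Negishi alkyne synthesis), the hindered C6–H not being removed so that C6 keeps its configuration.

Step 6
Reactants: 11 alkyne
Product: 13 (3R,4S,5R,6S)-3-(tert-butyldimethylsilyloxy)-6-[(E)-2-iodoethenyl]-1,1,5-trimethyl-4-(triethylsilyloxy)cyclohexane, via alkenylzirconocene chloride 12 (not isolated)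
Conditions: Cp2Zr(H)Cl (1.3 equiv), THF, rt; then I2, 0 °C
Reagents that add atoms: iodine, [I][I]
Why: Hydrozirconation adds Zr–H syn with zirconium at the terminal carbon, and iodinolysis of the C–Zr bond with retention gives the (E)-alkenyl iodide.

Step 7
Reactants: 13 alkenyl iodide; 14 ethynyltrimethylsilane
Product: 16 (3R,4S,5R,6R)-6-[(E)-but-1-en-3-yn-1-yl]-3-(tert-butyldimethylsilyloxy)-1,1,5-trimethyl-4-(triethylsilyloxy)cyclohexane, via silylated enyne 15 (not isolated)
Conditions: PdCl2(PPh3)2 (3 mol%), CuI (6 mol%), Et3N, THF, rt; then K2CO3 (0.2 equiv), MeOH, rt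
Reagents that add atoms: none
Why: Sonogashira coupling forms C8–C9 with retention of the E geometry, and methoxide then removes the C-silyl group while both O-silyl ethers are stable to K2CO3 in methanol.

Step 8
Reactants: 16 enyne
Product: 18 (3R,4S,5R,6R)-3-(tert-butyldimethylsilyloxy)-6-[(1E,3E)-4-iodo-3-methylbuta-1,3-dien-1-yl]-1,1,5-trimethyl-4-(triethylsilyloxy)cyclohexane, via alkenylalane 17 (not isolated)
Conditions: AlMe3 (3 equiv), Cp2ZrCl2 (0.3 equiv), CH2Cl2, 0 °C → rt; then I2, THF, −30 °C
Reagents that add atoms: trimethylaluminium, C[Al](C)C; iodine, [I][I]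
Why: Zirconium-catalysed syn carboalumination of the terminal alkyne (Negishi carboalumination) puts the methyl group on C9 and aluminium on C10, and iodinolysis with retention gives the (9E)-iodide.

Step 9
Reactants: 18 dienyl iodide
Product: 19 (3R,4S,5R,6R)-3-(tert-butyldimethylsilyloxy)-6-[(1E,3E)-4-iodo-3-methylbuta-1,3-dien-1-yl]-1,1,5-trimethylcyclohexan-4-ol
Conditions: PPTS (0.2 equiv), MeOH/CH2Cl2, 0 °C → rt, dark
Reagents that add atoms: none
Why: Selective acid-catalysed methanolysis, the secondary triethylsilyl ether being cleaved far faster than the hindered tert-butyldimethylsilyl ether, frees the C4 hydroxyl before the polyene exists.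

Step 10
Reactants: 20 dibromomethane; 21 tributyltin chloride
Product: 22 (dibromomethyl)tributylstannane
Conditions: LiN(iPr)2, THF/Et2O, −95 °C; then 21, −95 °C → rt
Reagents that add atoms: none
Why: Deprotonation of dibromomethane gives the lithium carbenoid, which is stannylated at carbon by substitution at tin before it can decompose.

Step 11
Reactants: 22 (dibromomethyl)tributylstannane (2.5 equiv); 23 (2E,4E,6E)-2,7-dimethylocta-2,4,6-trienedial
Product: 24 (1E,3E,5E,7E,9E)-3,8-dimethyl-1,10-bis(tributylstannyl)deca-1,3,5,7,9-pentaene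
Conditions: CrCl2 (10 equiv), LiI (4 equiv), THF/DMF, rt, dark
Reagents that add atoms: none
Why: Twofold Takai–Hodgson olefination, in which the geminal dichromium reagent formed from 22 adds to each aldehyde and eliminates to the (E)-alkenylstannane, adds C11 and C11' with the tin handles in place.

Step 12
Reactants: 19 dienyl iodide (2.2 equiv); 24 bis-stannane
Product: 25 (all-E)-(3R,3'R,4S,4'S,5R,5'R,6R,6'R)-3,3'-bis(tert-butyldimethylsilyloxy)-5,6,5',6'-tetrahydro-β,β-carotene-4,4'-diol
Conditions: Pd2(dba)3 (5 mol%), AsPh3 (40 mol%), NMP, rt → 40 °C, argon, dark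
Reagents that add atoms: none
Why: Twofold Stille coupling joins C10 to C11 at both ends with retention of configuration in both alkenyl partners and tolerates the free hydroxyls and silyl ethers.

Step 13
Reactants: 25 polyene diol
Product: 26 (all-E)-(3R,3'R,4S,4'S,5R,5'R,6R,6'R)-3,3'-bis(tert-butyldimethylsilyloxy)-5,6,5',6'-tetrahydro-β,β-carotene-4,4'-diyl bis(hydrogen sulfate), carried on as its bis(pyridinium) salt
Conditions: SO3·pyridine (10 equiv), pyridine/DMF, 40 °C, argon, dark
Reagents that add atoms: sulfur trioxide–pyridine complex, [O-]S(=O)(=O)[n+]1ccccc1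
Why: O-Sulfation with the mild SO3–amine complex can only occur at the two C4 hydroxyls, the C3 oxygens being silylated, and does not attack the polyene.

Step 14
Reactants: 26 bis-sulfate
Product: 27 (all-E)-(3R,3'R,4S,4'S,5R,5'R,6R,6'R)-5,6,5',6'-tetrahydro-β,β-carotene-3,3',4,4'-tetrol 4,4'-bis(hydrogen sulfate)
Conditions: Bu4NF (6 equiv), THF, rt → 40 °C, dark; then sulfonic acid resin (H+ form), MeOH, 0 °C
Reagents that add atoms: none
Why: Fluoride-mediated desilylation cleaves the two Si–O bonds while sulfate monoester anions are inert to fluoride and base, so no stereocentre or double bond is touched.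

**Compound list**

1 | (E)-penta-1,3-diene | C/C=C/C=C | starting material
2 | 4-methylpent-3-en-2-one | CC(=O)C=C(C)C | starting material
3 | 1-[(1S,2S)-2,6,6-trimethylcyclohex-3-en-1-yl]ethan-1-one (cis endo adduct, 5S,6S; not isolated) | CC(=O)[C@H]1[C@@H](C)C=CCC1(C)C | intermediate
4 | 1-[(1R,2S)-2,6,6-trimethylcyclohex-3-en-1-yl]ethan-1-one (trans ketone, 5S,6R) | CC(=O)[C@@H]1[C@@H](C)C=CCC1(C)C | intermediate
5 | (3R,4R,5R,6R)-6-acetyl-4-iodo-1,1,5-trimethylcyclohexan-3-yl acetate (trans-diaxial iodo acetate; not isolated) | CC(=O)[C@@H]1[C@@H](C)[C@@H](I)[C@H](OC(C)=O)CC1(C)C | intermediate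
6 | (3R,4S,5R,6R)-6-acetyl-4-hydroxy-1,1,5-trimethylcyclohexan-3-yl acetate (cis hydroxy acetate; not isolated) | CC(=O)[C@@H]1[C@@H](C)[C@H](O)[C@H](OC(C)=O)CC1(C)C | intermediate
7 | (3R,4S,5R,6R)-6-acetyl-1,1,5-trimethylcyclohexane-3,4-diol (both hydroxyls cis to acetyl, trans to the C5 methyl) | CC(=O)[C@@H]1[C@@H](C)[C@H](O)[C@H](O)CC1(C)C | intermediate
8 | (3R,4S,5R,6R)-6-acetyl-1,1,5-trimethyl-4-(triethylsilyloxy)cyclohexan-3-ol | CC(=O)[C@@H]1[C@@H](C)[C@H](O[Si](CC)(CC)CC)[C@H](O)CC1(C)C | intermediate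
9 | (3R,4S,5R,6R)-6-acetyl-3-(tert-butyldimethylsilyloxy)-1,1,5-trimethyl-4-(triethylsilyloxy)cyclohexane | CC(=O)[C@@H]1[C@@H](C)[C@H](O[Si](CC)(CC)CC)[C@H](O[Si](C)(C)C(C)(C)C)CC1(C)C | intermediate
10 | diethyl 1-[(3R,4S,5R,6R)-3-(tert-butyldimethylsilyloxy)-1,1,5-trimethyl-4-(triethylsilyloxy)cyclohexan-6-yl]ethenyl phosphate (not isolated) | C=C(OP(=O)(OCC)OCC)[C@@H]1[C@@H](C)[C@H](O[Si](CC)(CC)CC)[C@H](O[Si](C)(C)C(C)(C)C)CC1(C)C | intermediate
11 | (3R,4S,5R,6R)-3-(tert-butyldimethylsilyloxy)-6-ethynyl-1,1,5-trimethyl-4-(triethylsilyloxy)cyclohexane | C#C[C@@H]1[C@@H](C)[C@H](O[Si](CC)(CC)CC)[C@H](O[Si](C)(C)C(C)(C)C)CC1(C)C | intermediate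
12 | chloro-bis(cyclopentadienyl)[(E)-2-(ring)ethenyl]zirconium from 11 (not isolated) | Cl[Zr](C1C=CC=C1)(C2C=CC=C2)/C=C/[C@@H]3[C@@H](C)[C@H](O[Si](CC)(CC)CC)[C@H](O[Si](C)(C)C(C)(C)C)CC3(C)C | intermediate
13 | (3R,4S,5R,6S)-3-(tert-butyldimethylsilyloxy)-6-[(E)-2-iodoethenyl]-1,1,5-trimethyl-4-(triethylsilyloxy)cyclohexane | I/C=C/[C@@H]1[C@@H](C)[C@H](O[Si](CC)(CC)CC)[C@H](O[Si](C)(C)C(C)(C)C)CC1(C)C | intermediate
14 | ethynyltrimethylsilane | C[Si](C)(C)C#C | starting material
15 | (3R,4S,5R,6R)-3-(tert-butyldimethylsilyloxy)-1,1,5-trimethyl-4-(triethylsilyloxy)-6-[(E)-4-(trimethylsilyl)but-1-en-3-yn-1-yl]cyclohexane (not isolated) | C[Si](C)(C)C#C/C=C/[C@@H]1[C@@H](C)[C@H](O[Si](CC)(CC)CC)[C@H](O[Si](C)(C)C(C)(C)C)CC1(C)C | intermediate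
16 | (3R,4S,5R,6R)-6-[(E)-but-1-en-3-yn-1-yl]-3-(tert-butyldimethylsilyloxy)-1,1,5-trimethyl-4-(triethylsilyloxy)cyclohexane | C#C/C=C/[C@@H]1[C@@H](C)[C@H](O[Si](CC)(CC)CC)[C@H](O[Si](C)(C)C(C)(C)C)CC1(C)C | intermediate
17 | dimethyl[(1E,3E)-2-methyl-4-(ring)buta-1,3-dien-1-yl]alane from 16 (not isolated) | C[Al](C)/C=C(C)/C=C/[C@@H]1[C@@H](C)[C@H](O[Si](CC)(CC)CC)[C@H](O[Si](C)(C)C(C)(C)C)CC1(C)C | intermediate
18 | (3R,4S,5R,6R)-3-(tert-butyldimethylsilyloxy)-6-[(1E,3E)-4-iodo-3-methylbuta-1,3-dien-1-yl]-1,1,5-trimethyl-4-(triethylsilyloxy)cyclohexane | I/C=C(C)/C=C/[C@@H]1[C@@H](C)[C@H](O[Si](CC)(CC)CC)[C@H](O[Si](C)(C)C(C)(C)C)CC1(C)C | intermediate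
19 | (3R,4S,5R,6R)-3-(tert-butyldimethylsilyloxy)-6-[(1E,3E)-4-iodo-3-methylbuta-1,3-dien-1-yl]-1,1,5-trimethylcyclohexan-4-ol | I/C=C(C)/C=C/[C@@H]1[C@@H](C)[C@H](O)[C@H](O[Si](C)(C)C(C)(C)C)CC1(C)C | intermediate
20 | dibromomethane | BrCBr | starting material
21 | tributyltin chloride | CCCC[Sn](Cl)(CCCC)CCCC | starting material
22 | (dibromomethyl)tributylstannane | CCCC[Sn](CCCC)(CCCC)C(Br)Br | intermediate
23 | (2E,4E,6E)-2,7-dimethylocta-2,4,6-trienedial | O=C\C(C)=C\C=C\C=C(C)\C=O | starting material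
24 | (1E,3E,5E,7E,9E)-3,8-dimethyl-1,10-bis(tributylstannyl)deca-1,3,5,7,9-pentaene | CCCC[Sn](CCCC)(CCCC)/C=C/C(C)=C/C=C/C=C(C)/C=C/[Sn](CCCC)(CCCC)CCCC | intermediate
25 | (all-E)-(3R,3'R,4S,4'S,5R,5'R,6R,6'R)-3,3'-bis(tert-butyldimethylsilyloxy)-5,6,5',6'-tetrahydro-β,β-carotene-4,4'-diol | CC(/C=C/C=C(C)/C=C/[C@@H]1[C@@H](C)[C@H](O)[C@H](O[Si](C)(C)C(C)(C)C)CC1(C)C)=C\C=C\C=C(C)\C=C\C=C(C)\C=C\[C@@H]1[C@@H](C)[C@H](O)[C@H](O[Si](C)(C)C(C)(C)C)CC1(C)C | intermediate
26 | (all-E)-(3R,3'R,4S,4'S,5R,5'R,6R,6'R)-3,3'-bis(tert-butyldimethylsilyloxy)-5,6,5',6'-tetrahydro-β,β-carotene-4,4'-diyl bis(hydrogen sulfate) | CC(/C=C/C=C(C)/C=C/[C@@H]1[C@@H](C)[C@H](OS(=O)(=O)O)[C@H](O[Si](C)(C)C(C)(C)C)CC1(C)C)=C\C=C\C=C(C)\C=C\C=C(C)\C=C\[C@@H]1[C@@H](C)[C@H](OS(=O)(=O)O)[C@H](O[Si](C)(C)C(C)(C)C)CC1(C)C | intermediate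
27 | (all-E)-(3R,3'R,4S,4'S,5R,5'R,6R,6'R)-5,6,5',6'-tetrahydro-β,β-carotene-3,3',4,4'-tetrol 4,4'-bis(hydrogen sulfate) | CC(/C=C/C=C(C)/C=C/[C@@H]1[C@@H](C)[C@H](OS(=O)(=O)O)[C@H](O)CC1(C)C)=C\C=C\C=C(C)\C=C\C=C(C)\C=C\[C@@H]1[C@@H](C)[C@H](OS(=O)(=O)O)[C@H](O)CC1(C)C | target

**Step count**

Total: 14 steps. Longest linear sequence: 12 steps (steps 1–9 and 12–14); the central bis-stannane takes 2 steps (10–11).

**Steps most likely to fail**

Step 1. The hindered enone may not turn over under the chiral Lewis acid, or face and endo/exo discrimination may be too low, so that 4 would be formed with insufficient enantiomeric purity. The fallback uses known chemistry and sets out from 1 and 2. AlCl3 (cat.) in CH2Cl2 should give the racemic cis adduct F1, and NaOMe equilibration the racemic trans ketone F2. This is taken through the conditions of step 2, by way of the racemic iodo acetate F3 and the racemic hydroxy acetate F4, to the racemic diol F5. Acylation of the equatorial C4 hydroxyl with (1S)-camphanic chloride (pyridine, DMAP) gives two diastereomeric esters that are separated by crystallisation or chromatography. The one from the (3R,4S,5R,6R) series, the 4-O-camphanate F6, is saponified (LiOH, THF/H2O) and the route is rejoined at 7.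

Step 2. Iodonium formation and opening may occur with poor facial selectivity, the acetyl oxygen may capture the iodonium ion, or the ketone may be iodinated at the α-position. The fallback sets the face by an irreversible, sterically controlled epoxidation and sets out from 4. mCPBA (CH2Cl2, NaHCO3) should attack the open face anti to the axial C1 methyl to give the epoxide F7. Hot acetic acid opens it trans-diaxially at C3 to the trans hydroxy acetate F8. MsCl/Et3N gives the mesylate F9. Heating F9 in wet AcOH with KOAc lets the neighbouring acetate displace the C4 mesylate with inversion, and water opens the acetoxonium ion to the cis hydroxy acetate 6. The last operation of step 2 (K2CO3, MeOH) then gives 7.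

Step 12. The second coupling may stall, or the pentaenyl bis-stannane may suffer protodestannylation or homocoupling, with E/Z scrambling of the growing polyene. The fallback is tin-free with reversed polarity and sets out from 23 and 16. Takai olefination of 23 (CHI3, CrCl2, THF) should give the bis-iodide F10. Enyne 16 is carboaluminated as in step 8 to the alane 17, which is not iodinated but treated with ZnCl2, Pd(PPh3)4 and F10 (0.45 equiv) in a Negishi alkenyl–alkenyl coupling to give the fully silylated polyene F11. Selective removal of the triethylsilyl groups (PPTS, MeOH/CH2Cl2) rejoins the route at 25.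

**Further compounds**

F1 | step 1 | racemic 1-[(1RS,2RS)-2,6,6-trimethylcyclohex-3-en-1-yl]ethan-1-one (cis adduct) | CC(=O)[C@H]1[C@@H](C)C=CCC1(C)C.CC(=O)[C@@H]1[C@H](C)C=CCC1(C)C
F2 | step 1 | racemic 1-[(1RS,2SR)-2,6,6-trimethylcyclohex-3-en-1-yl]ethan-1-one (trans ketone) | CC(=O)[C@@H]1[C@@H](C)C=CCC1(C)C.CC(=O)[C@H]1[C@H](C)C=CCC1(C)C
F3 | step 1 | racemic trans-diaxial iodo acetate (racemate of 5) | CC(=O)[C@@H]1[C@@H](C)[C@@H](I)[C@H](OC(C)=O)CC1(C)C.CC(=O)[C@H]1[C@H](C)[C@H](I)[C@@H](OC(C)=O)CC1(C)C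
F4 | step 1 | racemic cis hydroxy acetate (racemate of 6) | CC(=O)[C@@H]1[C@@H](C)[C@H](O)[C@H](OC(C)=O)CC1(C)C.CC(=O)[C@H]1[C@H](C)[C@@H](O)[C@@H](OC(C)=O)CC1(C)C
F5 | step 1 | racemic 6-acetyl-1,1,5-trimethylcyclohexane-3,4-diol (racemate of 7) | CC(=O)[C@@H]1[C@@H](C)[C@H](O)[C@H](O)CC1(C)C.CC(=O)[C@H]1[C@H](C)[C@@H](O)[C@@H](O)CC1(C)C
F6 | step 1 | (3R,4S,5R,6R)-6-acetyl-3-hydroxy-1,1,5-trimethylcyclohexan-4-yl (1S,4R)-camphanate | CC(=O)[C@@H]1[C@@H](C)[C@H](OC(=O)[C@@]23CC[C@@](C)(C(=O)O2)C3(C)C)[C@H](O)CC1(C)C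
F7 | step 2 | (3S,4R,5R,6R)-6-acetyl-3,4-epoxy-1,1,5-trimethylcyclohexane (epoxide trans to acetyl) | CC(=O)[C@@H]1[C@@H](C)[C@H]2O[C@H]2CC1(C)C
F8 | step 2 | (3R,4R,5R,6R)-6-acetyl-4-hydroxy-1,1,5-trimethylcyclohexan-3-yl acetate (trans-diaxial) | CC(=O)[C@@H]1[C@@H](C)[C@@H](O)[C@H](OC(C)=O)CC1(C)C
F9 | step 2 | (3R,4R,5R,6R)-6-acetyl-4-(methanesulfonyloxy)-1,1,5-trimethylcyclohexan-3-yl acetate | CC(=O)[C@@H]1[C@@H](C)[C@@H](OS(C)(=O)=O)[C@H](OC(C)=O)CC1(C)C
F10 | step 12 | (1E,3E,5E,7E,9E)-1,10-diiodo-3,8-dimethyldeca-1,3,5,7,9-pentaene | I/C=C/C(C)=C/C=C/C=C(C)/C=C/I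
F11 | step 12 | (all-E)-(3R,3'R,4S,4'S,5R,5'R,6R,6'R)-3,3'-bis(tert-butyldimethylsilyloxy)-4,4'-bis(triethylsilyloxy)-5,6,5',6'-tetrahydro-β,β-carotene | CC(/C=C/C=C(C)/C=C/[C@@H]1[C@@H](C)[C@H](O[Si](CC)(CC)CC)[C@H](O[Si](C)(C)C(C)(C)C)CC1(C)C)=C\C=C\C=C(C)\C=C\C=C(C)\C=C\[C@@H]1[C@@H](C)[C@H](O[Si](CC)(CC)CC)[C@H](O[Si](C)(C)C(C)(C)C)CC1(C)C
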